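3 questions stand on two flasks, and one amount carries the comparison: the target that can form while a flask is warm.

| flask | substrate | reagent in the second phase | temperature | remark | time | volume of the second phase over the first |
|---|---|---|---|---|---|---|
| maple | 0.013 M (fed, over 4.0 h) | 0.024 M | −15 °C | run made earlier; the fed solution adds 0.10 times the starting volume |  |  |
| alder | 0.030 M (fed, over 4.0 h) | 0.024 M | 15 °C | run made earlier; the fed solution adds 0.10 times the starting volume |  |  |
| east | 0.020 M (fed, over 4.0 h) | 0.0240 M |  | at −10 °C until 50 min, from then on at 40 °C; the fed solution adds 0.10 times the starting volume | 4.0 h | 0.50 |
| north-east | 0.020 M (fed, over 2.0 h) | 0.0240 M |  | at −10 °C throughout; the fed solution adds 0.10 times the starting volume | 4.0 h | 0.50 |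

maple run (percent of the substrate charged): time / h: target / % = 1.33: 0.1; 2.50: 6.5; 4.00: 19.9; 5.00: 27.5

alder run (percent of the substrate charged): time / min: target / % = 12.0: 2.2; 25.0: 0; 50.0: 2.6; 80.0: 10.0

(each reading ± 1 percentage point)

- which of the two ends with the higher amount of target, in percent of the substrate charged ("neither" if they lie within 2 percentage points) (east / north-east / neither)
- target at the end, in percent of the substrate charged, east
- target at the end, in percent of the substrate charged, north-east

- charges are per starting volume, the dose included; the dosed solution carries all of it
- in the second phase: reagent in the second phase; everything else is in the first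
- charges count per volume of the first phase; a concentration in a rate is the amount of a species over the volume of its own phase; every rate counts per litre of the first phase
- the numbers in the tables scatter by 1 percentage point (one standard deviation)
- the earlier runs hold the two phases in the same ratio of volumes as the flask asked about
- percentages count the whole charge, also what has not yet gone in

1. Main step alone. If substrate turns to target as it enters, east makes target at its feed rate, 0.00500 M h⁻¹, and the zero of the scale is the whole charge as target when the feed ends.

2. Add a ceiling. Between 50.0 min and 80.0 min, alder gains 0.00444 M h⁻¹, a reading from two points that each scatter by 1 percentage point. This lies below the east feed. My reckoning assumes that this gain marks a rate-limiting step, the supply of reagent across the phases, and that warming east to 40 °C leaves it unchanged. The warm allowance 0.0141 M is then this ceiling multiplied by the time after the change of temperature, an amount of target that this reckoning takes as the same for a substrate charge above it. It is smaller than the reagent charge.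

3. Add the cold. Maple shows 0.1 % at 1.33 h, so I count nothing from the first 50 min of east. East then reaches 70.3 % of its charge. North-east stays at −10 °C, where the nearest evidence is maple's late gain, 9.88 × 10⁻⁴ M h⁻¹, which is below the ceiling. Over 4.0 h that gives 19.8 %, though maple ran colder, at −15 °C.

The forecast chooses east, with 72 % for east and 31 % for north-east, which is above my figure for north-east. For east it holds that "target tracks the feed"; my reckoning holds it to the allowance instead.

The flasks give east, with 68.5 % for east and 30.7 % for north-east.

    reagent in the reaction phase ⇌ reagent in the second phase, rate k1*([reagent in the reaction phase] - [reagent in the second phase]/K1) per volume of the first phase (partition coefficient = 0.850, kL = 0.0949 h⁻¹)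
    substrate + reagent in the reaction phase → target (k = 21.1 L mol⁻¹ h⁻¹, Ea = 62.0 kJ mol⁻¹)
    reagent in the reaction phase → decomposition product (k = 8.88 × 10⁻⁵ h⁻¹, Ea = 105 kJ mol⁻¹)
    (constants at −10 °C)

In east at 4.00 h, reagent in the reaction phase stands at 1.98 × 10⁻⁴ M, with a half-life of 0.062 h by the main step, against 3.10 h for reagent in the second phase to cross, while 32 % of the substrate charged remains. East holds 0.00379 M of reagent in the reaction phase at 0.833 h and receives 0.0104 M from the second phase by 4.00 h, together close to the allowance of 0.0141 M. The neighbour flask, east with 0.050 M of substrate, ends at 28.7 %, or 0.0143 M of target.

(All runs are simulated with made-up constants; the scatter is artificial.)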